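**Plan**

- Retrosynthesis, in order: first the single ring atom C2 (CMe2) is taken out of the oxepanone (bonds O1–C2 and C2–C3), leaving a cis-fused six-membered lactone; then the central CH2–CH2 bond of the ethylene bridge is cut; the lactone half goes back to 2-methylcyclohexane-1,3-dione and methyl acrylate, the hydroazulene half (cuts C5′–CH2, C7′–C8′, C1′–C8a′, C4′–C5′) to (S)-limonene and methyl methacrylate.
- Forward ring order: cyclohexane (bought) → helper lactone ring (step 2); cyclopentane by aldol closure of ozonised limonene (step 9) → cycloheptane by 7-endo acyl radical closure (step 14); fragments joined by alkyl–alkyl Suzuki coupling (step 21); oxepanone last (step 23), by ring enlargement of the lactone.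
- Enabling feature: in the oxepanone ring, the ring oxygen O1 (on C9a) and the carbonyl carbon C3 are bridged by one hydrogen-free, non-stereogenic ring atom, C2 (CMe2). Removing C2 leaves a δ-lactone (O1–C3 acyl bond, C3–C4–C5–C5a–C9a), so C2 can be inserted last as a dimethylcarbenoid.
- Stereochemistry: C5a/C9a from a CBS desymmetrisation (the lactone locks the cis fusion); C7 from equatorial methyl addition; C6 from hydroboration anti to two axial groups; C3a′ from (S)-limonene; C1′ from epoxidation anti to the C3a′ arm, then Wharton; C8a′ from radical H-atom transfer; C5′ from a convex-face Luche reduction relayed by a suprafacial [2,3]-Wittig shift.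

Key step: step 23

Remark: atoms are labelled as in the target (O1, C2–C9a in the benzoxepinone half; C1′–C8a′ in the hydroazulene half); compounds 12–19 are carried as both epimers at C6′, a center that becomes sp2 in step 15.

**Lactone fragment**

Step 1
Reactants: 1 2-methylcyclohexane-1,3-dione; 2 methyl acrylate
Product: 3 methyl 3-(1-methyl-2,6-dioxocyclohexyl)propanoate
Conditions: Et3N (0.2 equiv), MeCN, 60 °C
Reagents that add atoms: none
Why: Michael addition of the cyclic 1,3-dione at its only acidic carbon builds quaternary C5a with the arm C5–C4–C3; no stereocenter forms because 3 still has a mirror plane.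

Step 2
Reactants: 3 methyl 3-(1-methyl-2,6-dioxocyclohexyl)propanoate
Product: 5 (4aR,8aR)-4a-methylhexahydro-2H-chromene-2,5(3H)-dione (cis-fused keto lactone), via hydroxy ester 4 (not isolated)
Conditions: (S)-2-methyl-CBS-oxazaborolidine (0.2 equiv), catecholborane, toluene, −78 °C; then p-TsOH (cat.), toluene, 80 °C
Reagents that add atoms: none
Why: Corey–Bakshi–Shibata desymmetrising reduction of the prochiral 2,2-disubstituted 1,3-diketone should select one enantiotopic carbonyl (quaternary carbon as the large group) and deliver hydride anti to the larger C5a arm, setting C9a and C5a with the hydroxyl cis to the propanoate; acid-catalysed lactonisation then locks this cis relation in a six-membered helper ring.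

Step 3
Reactants: 5 (4aR,8aR)-4a-methylhexahydro-2H-chromene-2,5(3H)-dione
Product: 6 (4aS,8aR)-4a-methyl-5-methylideneoctahydro-2H-chromen-2-one
Conditions: Ph3PCH3Br, KOt-Bu, toluene, 80 °C
Reagents that add atoms: methyltriphenylphosphonium bromide, C[P+](c1ccccc1)(c1ccccc1)c1ccccc1.[Br-]
Why: Wittig methylenation of the ketone, which reacts in preference to the lactone carbonyl; no stereocenter is touched.

Step 4
Reactants: 6 (4aS,8aR)-4a-methyl-5-methylideneoctahydro-2H-chromen-2-one
Product: 7 (4aS,8aR)-6-hydroxy-4a-methyl-5-methylideneoctahydro-2H-chromen-2-one (both C7 carbinol epimers)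
Conditions: SeO2 (cat.), t-BuOOH, CH2Cl2, 25 °C
Reagents that add atoms: tert-butyl hydroperoxide, CC(C)(C)OO
Why: Selenium dioxide allylic hydroxylation (ene reaction, then [2,3]-shift) can reach only C7, the one allylic CH2, since C5a is quaternary; the epimers are not separated because C7 is oxidised next.

Step 5
Reactants: 7 (4aS,8aR)-6-hydroxy-4a-methyl-5-methylideneoctahydro-2H-chromen-2-one
Product: 8 (4aS,8aR)-4a-methyl-5-methylidenehexahydro-2H-chromene-2,6(3H)-dione
Conditions: Dess–Martin periodinane, NaHCO3, CH2Cl2, 0 °C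
Reagents that add atoms: none
Why: Dess–Martin oxidation of the allylic alcohol under buffered conditions gives the α-methylene ketone, which is used at once; no stereocenter is formed.

Step 6
Reactants: 8 (4aS,8aR)-4a-methyl-5-methylidenehexahydro-2H-chromene-2,6(3H)-dione
Product: 9 (4aS,6R,8aR)-6-hydroxy-4a,6-dimethyl-5-methylideneoctahydro-2H-chromen-2-one
Conditions: CeCl3, MeMgBr, THF, −78 °C; aq. NH4Cl
Reagents that add atoms: methylmagnesium bromide, C[Mg]Br
Why: Organocerium 1,2-addition to the enone carbonyl, far faster than attack on the lactone; in the chair that should dominate (lactone oxygen and C5a methyl axial) the 1,3-diaxial methyl blocks axial attack, so the methyl enters equatorially and the C7 hydroxyl ends axial, cis to the C5a methyl.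

**Hydroazulene fragment**

Step 7
Reactants: 10 (S)-(−)-limonene; 11 methyl methacrylate
Product: 12 methyl 2,4-dimethyl-4-[(1S)-4-methylcyclohex-3-en-1-yl]pentanoate (C6′ epimers)
Conditions: Fe(acac)3 (0.3 equiv), PhSiH3, EtOH/ethylene glycol, 60 °C
Reagents that add atoms: none
Why: Metal-hydride hydrogen-atom-transfer reductive olefin coupling (Giese type): Markovnikov H-atom transfer to the less hindered 1,1-disubstituted alkene gives the tertiary radical that adds to the methacrylate and creates quaternary C4′; the ring alkene reacts more slowly, and C6′ forms unselectively but is flattened in step 15.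

Step 8
Reactants: 12 methyl 2,4-dimethyl-4-[(1S)-4-methylcyclohex-3-en-1-yl]pentanoate
Product: 13 methyl (5S)-2,4,4-trimethyl-8-oxo-5-(2-oxoethyl)nonanoate
Conditions: O3, CH2Cl2/MeOH, −78 °C; then Me2S
Reagents that add atoms: ozone, [O-][O+]=O
Why: Ozonolysis of the only remaining alkene gives the 1,6-keto aldehyde; the limonene stereocenter (C3a′) is untouched.

Step 9
Reactants: 13 methyl (5S)-2,4,4-trimethyl-8-oxo-5-(2-oxoethyl)nonanoate
Product: 14 methyl 4-[(1R)-2-formyl-3-methylcyclopent-2-en-1-yl]-2,4-dimethylpentanoate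
Conditions: piperidine, AcOH, toluene, 60 °C
Reagents that add atoms: none
Why: Intramolecular aldol condensation through the piperidine enamine of the aldehyde, which attacks the methyl ketone, closes the cyclopentene (bond C1′–C8a′) as known for the parent limonene keto aldehyde; no new stereocenter remains.

Step 10
Reactants: 14 methyl 4-[(1R)-2-formyl-3-methylcyclopent-2-en-1-yl]-2,4-dimethylpentanoate
Product: 15 methyl 4-(1-formyl-5-methyl-6-oxabicyclo[3.1.0]hexan-2-yl)-2,4-dimethylpentanoate, epoxide oxygen trans to the side chain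
Conditions: H2O2, NaOH, MeOH, 0 °C
Reagents that add atoms: hydrogen peroxide, OO
Why: Weitz–Scheffer nucleophilic epoxidation of the enal; hydroperoxide adds to C1′ on the face anti to the bulky tert-alkyl arm on C3a′, which sets the C1′–O bond trans to C4′.

Step 11
Reactants: 15 epoxy aldehyde
Product: 16 methyl 4-[(1R,3S)-3-hydroxy-3-methyl-2-methylidenecyclopentyl]-2,4-dimethylpentanoate
Conditions: N2H4·H2O, AcOH (cat.), MeOH, 0 → 25 °C
Reagents that add atoms: none
Why: Wharton transposition: the epoxy hydrazone fragments with loss of N2 to the tertiary allylic alcohol, the C1′–O bond and its configuration being kept while the aldehyde carbon becomes the exocyclic CH2 (C8′).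

Step 12
Reactants: 16 methyl 4-[(1R,3S)-3-hydroxy-3-methyl-2-methylidenecyclopentyl]-2,4-dimethylpentanoate
Product: 17 4-[(1R,3S)-3-hydroxy-3-methyl-2-methylidenecyclopentyl]-2,4-dimethylpentanoic acid
Conditions: LiOH, THF/MeOH/H2O, 40 °C; then 1 M HCl
Reagents that add atoms: lithium hydroxide, [Li+].[OH-]
Why: Ester saponification; the base-stable tertiary allylic alcohol and the stereocenters are unaffected.

Step 13
Reactants: 17 4-[(1R,3S)-3-hydroxy-3-methyl-2-methylidenecyclopentyl]-2,4-dimethylpentanoic acid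
Product: 18 Se-phenyl 4-[(1R,3S)-3-hydroxy-3-methyl-2-methylidenecyclopentyl]-2,4-dimethylpentaneselenoate
Conditions: (PhSe)2, n-Bu3P, CH2Cl2, 25 °C
Reagents that add atoms: diphenyl diselenide, c1ccc(cc1)[Se][Se]c1ccccc1
Why: Selenoester formation through the acyloxyphosphonium salt; the hindered tertiary alcohol is not acylated.

Step 14
Reactants: 18 Se-phenyl selenoester
Product: 19 (1S,3aS,8aS)-1-hydroxy-1,4,4,6-tetramethyldecahydroazulen-7-one (cis-fused, C6′ epimers)
Conditions: (Me3Si)3SiH, AIBN (cat.), benzene, 80 °C, slow addition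
Reagents that add atoms: none
Why: 7-endo-trig acyl radical cyclisation onto the terminal carbon of the 1,1-disubstituted exocyclic alkene (exo attack would hit a fully substituted carbon) forms C7′–C8′ and the seven-membered ring; the tertiary C8a′ radical should take hydrogen from the silane on the face anti to C4′ and the C1′ methyl, which gives the cis ring fusion.

Step 15
Reactants: 19 (1S,3aS,8aS)-1-hydroxy-1,4,4,6-tetramethyldecahydroazulen-7-one
Product: 20 (1S,3aS,8aS)-1,4,4,6-tetramethyl-1,7-bis(triethylsilyloxy)-1,2,3,3a,4,5,8,8a-octahydroazulene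
Conditions: Et3SiCl, NaI, Et3N, MeCN, 25 → 60 °C
Reagents that add atoms: chlorotriethylsilane, CC[Si](Cl)(CC)CC
Why: Iodosilane made in the flask silylates the tertiary alcohol and, under equilibrating conditions, gives the more substituted (thermodynamic) silyl enol ether toward C6′, which removes the stereo-random C6′ center.

Step 16
Reactants: 20 bis(triethylsilyl) compound
Product: 21 (1S,3aS,8aS)-1,4,4,6-tetramethyl-1-(triethylsilyloxy)-2,3,3a,4,8,8a-hexahydroazulen-7(1H)-one
Conditions: Pd(OAc)2 (0.1 equiv), O2 (1 atm), DMSO, 25 °C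
Reagents that add atoms: none
Why: Saegusa–Ito dehydrogenation of the silyl enol ether; β-hydride elimination toward ring carbon C5′ gives the conjugated endocyclic enone C5′=C6′, and no stereocenter is formed.

Step 17
Reactants: 21 enone
Product: 22 (1S,3aS,7R,8aS)-1,4,4,6-tetramethyl-1-(triethylsilyloxy)-1,2,3,3a,4,7,8,8a-octahydroazulen-7-ol
Conditions: NaBH4, CeCl3·7H2O, MeOH, −78 °C
Reagents that add atoms: none
Why: Luche 1,2-reduction; hydride should attack C7′ from the convex face of the cis-fused bicycle (the face of the ring-fusion hydrogens), placing the hydroxyl on the concave face, cis to the cyclopentane ring.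

Step 18
Reactants: 22 allylic alcohol
Product: 23 tributyl({[(1S,3aS,7R,8aS)-1,4,4,6-tetramethyl-1-(triethylsilyloxy)-1,2,3,3a,4,7,8,8a-octahydroazulen-7-yl]oxy}methyl)stannane
Conditions: KH, Bu3SnCH2I, THF, 0 → 25 °C
Reagents that add atoms: tributyl(iodomethyl)stannane, CCCC[Sn](CCCC)(CCCC)CI
Why: Williamson etherification of the secondary allylic alkoxide; C7′ keeps its configuration.

Step 19
Reactants: 23 stannylmethyl ether
Product: 25 [(1S,3aS,5R,8aS)-1,4,4,6-tetramethyl-1-(triethylsilyloxy)-1,2,3,3a,4,5,8,8a-octahydroazulen-5-yl]methanol, via lithiomethyl ether 24 (not isolated)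
Conditions: n-BuLi, THF, −78 → 0 °C; H2O
Reagents that add atoms: none
Why: Still–Wittig [2,3]-sigmatropic rearrangement after tin–lithium exchange; the shift is suprafacial, so the CH2OH group arrives at C5′ on the face that carried the C7′ oxygen (sets C5′) and the alkene moves to C6′=C7′ as in the target.

Step 20
Reactants: 25 homoallylic alcohol
Product: 26 (1S,3aS,5R,8aS)-5-(bromomethyl)-1,4,4,6-tetramethyl-1-(triethylsilyloxy)-1,2,3,3a,4,5,8,8a-octahydroazulene
Conditions: CBr4, PPh3, CH2Cl2, 0 °C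
Reagents that add atoms: tetrabromomethane, BrC(Br)(Br)Br
Why: Appel bromination of the primary alcohol under neutral conditions; no stereocenter is involved.

**Union and end game**

Step 21
Reactants: 9 (4aS,6R,8aR)-6-hydroxy-4a,6-dimethyl-5-methylideneoctahydro-2H-chromen-2-one; 26 bromide
Product: 28 (4aS,5S,6R,8aR)-6-hydroxy-4a,6-dimethyl-5-{2-[(1S,3aS,5R,8aS)-1,4,4,6-tetramethyl-1-(triethylsilyloxy)-1,2,3,3a,4,5,8,8a-octahydroazulen-5-yl]ethyl}octahydro-2H-chromen-2-one, via B-alkyl-9-BBN 27 (not isolated)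
Conditions: 9-BBN (2.2 equiv), THF, 65 °C; then K3PO4·H2O, 26, Pd(OAc)2 (0.05 equiv), PCy3 (0.1 equiv), THF, 40 °C
Reagents that add atoms: none
Why: Hydroboration, then palladium-catalysed alkyl–alkyl Suzuki–Miyaura coupling of the B-alkyl-9-BBN with the primary bromide forms the CH2–CH2 bridge; C6 is set in the hydroboration, because the α face of the exocyclic alkene is shielded by the two flanking axial groups (C5a methyl, C7 hydroxyl), so hydrogen is delivered to C6 from the β face.

Step 22
Reactants: 28 coupled hydroxy lactone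
Product: 29 6-O-trimethylsilyl ether of 28
Conditions: TMSOTf, 2,6-lutidine, CH2Cl2, −78 → 0 °C
Reagents that add atoms: trimethylsilyl trifluoromethanesulfonate, C[Si](C)(C)OS(=O)(=O)C(F)(F)F
Why: Silylation of the remaining tertiary alcohol so that no acidic proton quenches the carbenoid in the next step; no stereocenter is touched.

Step 23
Reactants: 29 bis-silylated lactone
Product: 32 (5aS,6S,7R,9aR)-2,2,5a,7-tetramethyl-6-{2-[(1S,3aS,5R,8aS)-1,4,4,6-tetramethyl-1-(triethylsilyloxy)-1,2,3,3a,4,5,8,8a-octahydroazulen-5-yl]ethyl}-7-(trimethylsilyloxy)octahydro-1-benzoxepin-3(2H)-one, via lithium bromoalkoxide 30 (not isolated), via spiro epoxy ether 31 (not isolated)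
Conditions: Me2CBr2, n-BuLi, THF/Et2O/pentane, −110 °C; then 29, −110 → −20 °C; then MgBr2·OEt2, CH2Cl2, 0 → 25 °C
Reagents that add atoms: 2,2-dibromopropane, CC(C)(Br)Br
Why: Proposed new method: 2-bromo-2-lithiopropane adds to the lactone carbonyl C3 to give the tetrahedral lithium alkoxide 30, which closes 3-exo-tet on the tertiary bromide to the spiro epoxy ether 31; MgBr2 then opens the oxirane at C2 with a 1,2-shift of the ring oxygen O1 from C3 to C2 through a bridged oxonium ion while the oxirane oxygen becomes the C3 carbonyl. The closest known reactions are the formation of epoxy ethers from tertiary α-bromo ketones and alkoxides with their rearrangement to α-alkoxy ketones, the addition of lithium halocarbenoids to esters, and the one-carbon enlargement of lactones to oxacycloalkan-3-ones by diazo ketone O–H insertion. The transient oxirane closes by intramolecular Williamson displacement, and the oxepanone is formed not by cyclisation but by enlargement of the six-membered lactone, a net insertion of the C2 atom into the acyl–oxygen bond. No stereocenter is created (C2 carries two methyl groups, C3 becomes the ketone), and C9a keeps its configuration because the C9a–O1 bond is never broken, so the cis ring fusion is inherited from the lactone. The step needs carbonyl addition to outrun α-deprotonation, oxirane closure to outrun Favorskii or elimination pathways, and oxygen to migrate in preference to C4 or methyl; these are secured by the weakly basic carbenoid at −110 °C, by the alkoxide being held on C3 so that no free bromo ketone meets free base, and by lone-pair participation of O1 next to the developing tertiary cation at C2.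

Step 24
Reactants: 32 bis-silylated target
Product: 33 (5aS,6S,7R,9aR)-7-hydroxy-6-{2-[(1S,3aS,5R,8aS)-1-hydroxy-1,4,4,6-tetramethyl-1,2,3,3a,4,5,8,8a-octahydroazulen-5-yl]ethyl}-2,2,5a,7-tetramethyloctahydro-1-benzoxepin-3(2H)-one (CNP0194989.5)
Conditions: HF·pyridine, THF, 0 → 25 °C
Reagents that add atoms: none
Why: Fluoride-mediated cleavage of both silyl ethers releases the two tertiary alcohols; the α-alkoxy ketone and the trisubstituted alkene are stable to these conditions and no stereocenter is touched.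

**Compound list**

1 | 2-methylcyclohexane-1,3-dione | CC1C(=O)CCCC1=O | starting material
2 | methyl acrylate | C=CC(=O)OC | starting material
3 | methyl 3-(1-methyl-2,6-dioxocyclohexyl)propanoate | COC(=O)CCC1(C)C(=O)CCCC1=O | intermediate
4 | methyl 3-[(1R,2R)-2-hydroxy-1-methyl-6-oxocyclohexyl]propanoate | O=C1[C@](C)(CCC(=O)OC)[C@H](O)CCC1 | intermediate
5 | (4aR,8aR)-4a-methylhexahydro-2H-chromene-2,5(3H)-dione | O=C1[C@]2(C)CCC(=O)O[C@@H]2CCC1 | intermediate
6 | (4aS,8aR)-4a-methyl-5-methylideneoctahydro-2H-chromen-2-one | C=C1[C@]2(C)CCC(=O)O[C@@H]2CCC1 | intermediate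
7 | (4aS,8aR)-6-hydroxy-4a-methyl-5-methylideneoctahydro-2H-chromen-2-one, both carbinol epimers | C=C1[C@]2(C)CCC(=O)O[C@@H]2CCC1O | intermediate
8 | (4aS,8aR)-4a-methyl-5-methylidenehexahydro-2H-chromene-2,6(3H)-dione | C=C1[C@]2(C)CCC(=O)O[C@@H]2CCC1=O | intermediate
9 | (4aS,6R,8aR)-6-hydroxy-4a,6-dimethyl-5-methylideneoctahydro-2H-chromen-2-one | C=C1[C@]2(C)CCC(=O)O[C@@H]2CC[C@@]1(C)O | intermediate
10 | (S)-(−)-limonene, (4S)-1-methyl-4-(prop-1-en-2-yl)cyclohex-1-ene | CC1=CC[C@H](CC1)C(C)=C | starting material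
11 | methyl methacrylate | C=C(C)C(=O)OC | starting material
12 | methyl 2,4-dimethyl-4-[(1S)-4-methylcyclohex-3-en-1-yl]pentanoate, both C2 epimers | CC1=CC[C@H](CC1)C(C)(C)CC(C)C(=O)OC | intermediate
13 | methyl (5S)-2,4,4-trimethyl-8-oxo-5-(2-oxoethyl)nonanoate, both C2 epimers | CC(=O)CC[C@@H](CC=O)C(C)(C)CC(C)C(=O)OC | intermediate
14 | methyl 4-[(1R)-2-formyl-3-methylcyclopent-2-en-1-yl]-2,4-dimethylpentanoate | CC1=C(C=O)[C@H](CC1)C(C)(C)CC(C)C(=O)OC | intermediate
15 | methyl 4-(1-formyl-5-methyl-6-oxabicyclo[3.1.0]hexan-2-yl)-2,4-dimethylpentanoate, epoxide oxygen trans to the side chain | O=C[C@]12O[C@@]1(C)CC[C@@H]2C(C)(C)CC(C)C(=O)OC | intermediate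
16 | methyl 4-[(1R,3S)-3-hydroxy-3-methyl-2-methylidenecyclopentyl]-2,4-dimethylpentanoate | C=C1[C@@H](C(C)(C)CC(C)C(=O)OC)CC[C@]1(C)O | intermediate
17 | 4-[(1R,3S)-3-hydroxy-3-methyl-2-methylidenecyclopentyl]-2,4-dimethylpentanoic acid | C=C1[C@@H](C(C)(C)CC(C)C(=O)O)CC[C@]1(C)O | intermediate
18 | Se-phenyl 4-[(1R,3S)-3-hydroxy-3-methyl-2-methylidenecyclopentyl]-2,4-dimethylpentaneselenoate | C=C1[C@@H](C(C)(C)CC(C)C(=O)[Se]c2ccccc2)CC[C@]1(C)O | intermediate
19 | (1S,3aS,8aS)-1-hydroxy-1,4,4,6-tetramethyldecahydroazulen-7-one, cis-fused, both C6 epimers | CC1C(=O)C[C@H]2[C@H](CC[C@]2(C)O)C(C)(C)C1 | intermediate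
20 | (1S,3aS,8aS)-1,4,4,6-tetramethyl-1,7-bis(triethylsilyloxy)-1,2,3,3a,4,5,8,8a-octahydroazulene | CC1=C(O[Si](CC)(CC)CC)C[C@H]2[C@H](CC[C@]2(C)O[Si](CC)(CC)CC)C(C)(C)C1 | intermediate
21 | (1S,3aS,8aS)-1,4,4,6-tetramethyl-1-(triethylsilyloxy)-2,3,3a,4,8,8a-hexahydroazulen-7(1H)-one | O=C1C[C@H]2[C@H](CC[C@]2(C)O[Si](CC)(CC)CC)C(C)(C)C=C1C | intermediate
22 | (1S,3aS,7R,8aS)-1,4,4,6-tetramethyl-1-(triethylsilyloxy)-1,2,3,3a,4,7,8,8a-octahydroazulen-7-ol | O[C@@H]1C[C@H]2[C@H](CC[C@]2(C)O[Si](CC)(CC)CC)C(C)(C)C=C1C | intermediate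
23 | tributyl({[(1S,3aS,7R,8aS)-1,4,4,6-tetramethyl-1-(triethylsilyloxy)-1,2,3,3a,4,7,8,8a-octahydroazulen-7-yl]oxy}methyl)stannane | CCCC[Sn](CCCC)(CCCC)CO[C@@H]1C[C@H]2[C@H](CC[C@]2(C)O[Si](CC)(CC)CC)C(C)(C)C=C1C | intermediate
24 | lithiomethyl ether of 22 (α-alkoxymethyllithium) | [Li]CO[C@@H]1C[C@H]2[C@H](CC[C@]2(C)O[Si](CC)(CC)CC)C(C)(C)C=C1C | intermediate
25 | [(1S,3aS,5R,8aS)-1,4,4,6-tetramethyl-1-(triethylsilyloxy)-1,2,3,3a,4,5,8,8a-octahydroazulen-5-yl]methanol | CC1=CC[C@H]2[C@H](CC[C@]2(C)O[Si](CC)(CC)CC)C(C)(C)[C@@H]1CO | intermediate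
26 | (1S,3aS,5R,8aS)-5-(bromomethyl)-1,4,4,6-tetramethyl-1-(triethylsilyloxy)-1,2,3,3a,4,5,8,8a-octahydroazulene | CC1=CC[C@H]2[C@H](CC[C@]2(C)O[Si](CC)(CC)CC)C(C)(C)[C@@H]1CBr | intermediate
27 | 9-{[(4aS,5S,6R,8aR)-6-hydroxy-4a,6-dimethyl-2-oxooctahydro-2H-chromen-5-yl]methyl}-9-borabicyclo[3.3.1]nonane | C1CC2CCCC(C1)B2C[C@H]1[C@]2(C)CCC(=O)O[C@@H]2CC[C@@]1(C)O | intermediate
28 | (4aS,5S,6R,8aR)-6-hydroxy-4a,6-dimethyl-5-{2-[(1S,3aS,5R,8aS)-1,4,4,6-tetramethyl-1-(triethylsilyloxy)-1,2,3,3a,4,5,8,8a-octahydroazulen-5-yl]ethyl}octahydro-2H-chromen-2-one | CC1=CC[C@H]2[C@H](CC[C@]2(C)O[Si](CC)(CC)CC)C(C)(C)[C@@H]1CC[C@H]1[C@]2(C)CCC(=O)O[C@@H]2CC[C@@]1(C)O | intermediate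
29 | 6-O-trimethylsilyl ether of 28 | CC1=CC[C@H]2[C@H](CC[C@]2(C)O[Si](CC)(CC)CC)C(C)(C)[C@@H]1CC[C@H]1[C@]2(C)CCC(=O)O[C@@H]2CC[C@@]1(C)O[Si](C)(C)C | intermediate
30 | lithium alkoxide of the 2-(2-bromopropan-2-yl) lactol derived from 29 (tetrahedral adduct at C3) | CC1=CC[C@H]2[C@H](CC[C@]2(C)O[Si](CC)(CC)CC)C(C)(C)[C@@H]1CC[C@H]1[C@]2(C)CCC([O-])(C(C)(C)Br)O[C@@H]2CC[C@@]1(C)O[Si](C)(C)C.[Li+] | intermediate
31 | spiro epoxy ether: 3′,3′-dimethylspiro[octahydrochromene-2,2′-oxirane] derived from 29 | CC1=CC[C@H]2[C@H](CC[C@]2(C)O[Si](CC)(CC)CC)C(C)(C)[C@@H]1CC[C@H]1[C@]2(C)CCC3(OC3(C)C)O[C@@H]2CC[C@@]1(C)O[Si](C)(C)C | intermediate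
32 | (5aS,6S,7R,9aR)-2,2,5a,7-tetramethyl-6-{2-[(1S,3aS,5R,8aS)-1,4,4,6-tetramethyl-1-(triethylsilyloxy)-1,2,3,3a,4,5,8,8a-octahydroazulen-5-yl]ethyl}-7-(trimethylsilyloxy)octahydro-1-benzoxepin-3(2H)-one | CC1=CC[C@H]2[C@H](CC[C@]2(C)O[Si](CC)(CC)CC)C(C)(C)[C@@H]1CC[C@H]1[C@]2(C)CCC(=O)C(C)(C)O[C@@H]2CC[C@@]1(C)O[Si](C)(C)C | intermediate
33 | (5aS,6S,7R,9aR)-7-hydroxy-6-{2-[(1S,3aS,5R,8aS)-1-hydroxy-1,4,4,6-tetramethyl-1,2,3,3a,4,5,8,8a-octahydroazulen-5-yl]ethyl}-2,2,5a,7-tetramethyloctahydro-1-benzoxepin-3(2H)-one | CC1=CC[C@H]2[C@H](CC[C@]2(C)O)C(C)(C)[C@@H]1CC[C@H]1[C@]2(C)CCC(=O)C(C)(C)O[C@@H]2CC[C@@]1(C)O | target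

**Step count and risks**

Total step count: 24. Longest linear sequence: 18 steps (steps 7–20, then 21–24).

Steps most likely to fail:

1. Step 23 (Proposed new method). The carbenoid may deprotonate the lactone instead of adding; the ring-opened bromo ketone may undergo Favorskii contraction or lose HBr; methyl or C4 may migrate in place of oxygen. Fallback with known chemistry, from 29 back to 32: i-Bu2AlH at −78 °C should reduce the lactone to the lactol F1. Diphenylsulfonium isopropylide (Corey–Chaykovsky epoxidation of the open hydroxy aldehyde form) should then give the trisubstituted epoxy alcohol F2. Camphorsulfonic acid should induce epoxide-opening cyclisation by the C9a hydroxyl at the tertiary epoxide carbon (7-endo) to the oxepan-3-ol F3. Dess–Martin oxidation of F3 returns to 32.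

2. Step 21. Oxidative addition into the β-branched primary bromide may be slow, and β-hydride elimination or protodeboronation may compete. Fallback, from 9 and 25 back to 29 (step 22 is then not needed):
   - 25 is converted by Mitsunobu reaction with 1-phenyl-1H-tetrazole-5-thiol into the sulfide F4 and oxidised ((NH4)6Mo7O24, H2O2) to the sulfone F5.
   - 9 is hydroborated with 9-BBN and oxidised (NaBO3·4H2O) to the diol F6; Dess–Martin oxidation gives the hydroxy aldehyde F7, and silylation (TMSOTf, 2,6-lutidine) the protected aldehyde F8.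
   - Julia–Kocienski olefination of F8 with F5 (KN(SiMe3)2, THF, −78 °C) gives the (E)-alkene F9, whose disubstituted double bond is reduced selectively with diimide (2-nitrobenzenesulfonyl hydrazide, Et3N) to 29.

3. Step 19. A [1,2]-shift or simple protonation of the carbanion may compete with the [2,3]-shift at the hindered C5′ terminus next to the quaternary carbon. Fallback, from 22 back to 25: phenyl isocyanate gives the N-phenylcarbamate F10. Deprotonation (MeLi), then CuI and (isopropoxydimethylsilyl)methylmagnesium chloride should effect syn-selective SN2′ substitution to the silane F11. Tamao oxidation (H2O2, KF, KHCO3) then gives 25.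

**Further compounds**

F1 | step 23 | lactol from 29 (2-hydroxy-octahydrochromene) | CC1=CC[C@H]2[C@H](CC[C@]2(C)O[Si](CC)(CC)CC)C(C)(C)[C@@H]1CC[C@H]1[C@]2(C)CCC(O)O[C@@H]2CC[C@@]1(C)O[Si](C)(C)C
F2 | step 23 | epoxy alcohol: C9a hydroxyl free, C5a arm ending in a 3,3-dimethyloxiran-2-yl group | CC1=CC[C@H]2[C@H](CC[C@]2(C)O[Si](CC)(CC)CC)C(C)(C)[C@@H]1CC[C@H]1[C@](C)(CCC2OC2(C)C)[C@H](O)CC[C@@]1(C)O[Si](C)(C)C
F3 | step 23 | oxepan-3-ol: 3-hydroxy analogue of 32 | CC1=CC[C@H]2[C@H](CC[C@]2(C)O[Si](CC)(CC)CC)C(C)(C)[C@@H]1CC[C@H]1[C@]2(C)CCC(O)C(C)(C)O[C@@H]2CC[C@@]1(C)O[Si](C)(C)C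
F4 | step 21 | 1-phenyl-1H-tetrazol-5-yl sulfide of 25 | CC1=CC[C@H]2[C@H](CC[C@]2(C)O[Si](CC)(CC)CC)C(C)(C)[C@@H]1CSc1nnnn1-c1ccccc1
F5 | step 21 | 1-phenyl-1H-tetrazol-5-yl sulfone of 25 | CC1=CC[C@H]2[C@H](CC[C@]2(C)O[Si](CC)(CC)CC)C(C)(C)[C@@H]1CS(=O)(=O)c1nnnn1-c1ccccc1
F6 | step 21 | (4aS,5R,6R,8aR)-6-hydroxy-5-(hydroxymethyl)-4a,6-dimethyloctahydro-2H-chromen-2-one | OC[C@H]1[C@]2(C)CCC(=O)O[C@@H]2CC[C@@]1(C)O
F7 | step 21 | (4aS,5S,6R,8aR)-6-hydroxy-4a,6-dimethyl-2-oxooctahydro-2H-chromene-5-carbaldehyde | O=C[C@H]1[C@]2(C)CCC(=O)O[C@@H]2CC[C@@]1(C)O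
F8 | step 21 | 6-O-trimethylsilyl ether of F7 | O=C[C@H]1[C@]2(C)CCC(=O)O[C@@H]2CC[C@@]1(C)O[Si](C)(C)C
F9 | step 21 | (E)-alkene: 29 with a CH=CH bridge | CC1=CC[C@H]2[C@H](CC[C@]2(C)O[Si](CC)(CC)CC)C(C)(C)[C@@H]1/C=C/[C@H]1[C@]2(C)CCC(=O)O[C@@H]2CC[C@@]1(C)O[Si](C)(C)C
F10 | step 19 | N-phenylcarbamate of 22 | O=C(Nc1ccccc1)O[C@@H]1C[C@H]2[C@H](CC[C@]2(C)O[Si](CC)(CC)CC)C(C)(C)C=C1C
F11 | step 19 | isopropoxydimethylsilylmethyl compound: 25 with CH2Si(Me)2(O-i-Pr) in place of CH2OH | CC1=CC[C@H]2[C@H](CC[C@]2(C)O[Si](CC)(CC)CC)C(C)(C)[C@@H]1C[Si](C)(C)OC(C)C
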